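**Retrosynthetic overview**

1. Target 15 ⇐ quinone 14 (H2, Pd/C: quinone reduction and benzyl ester hydrogenolysis together) ⇐ dimethyl ether 13 (oxidative demethylation).
2. 13 ⇐ alkene 8 + acetaldehyde 11 + acyl bromide 10 + a hydrosilane in one flask: an enantioconvergent nickel-hydride coupling forms the side-chain bond between the carbinol CH (bearing CH3 and the succinyl ester oxygen) and its neighbouring CH2, sets the (R) carbinol centre, brings in the whole succinate and saturates the alkene.
3. Enabling feature: that carbinol carbon is the O-bearing carbon of an ester of a dialkyl carbinol, so its O–C(=O) group lets CH3CHO and an acyl bromide give a 1-bromoethyl ester whose radical is captured at nickel under carbonyl-oxygen chelation; its CH2 partner ends an unbranched three-carbon chain on C3 of the lactone ring (ring B), so it is the terminal carbon of an allyl group.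
4. 8 ⇐ amide 3 + (R)-2-allyloxirane 6 (from (R)-epichlorohydrin 4): ortho-metalation at the ring CH between the amide and a methoxy group, epoxide opening, lactonisation. Benzene ring A is bought, ring B is closed in step 4, and no ring is made after that.

Key step: step 6

Assumption: the sense of induction of the chiral bis(oxazoline)–nickel catalyst in step 6 is not taken as known for this substrate; the ligand antipode that gives the (R) ester is to be fixed in a model coupling with a simple 1-alkene.

**Route**

Step 1
Reactants: 1 2,5-dimethoxybenzoic acid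
Product: 3 N,N-diethyl-2,5-dimethoxybenzamide, via acid chloride 2 (not isolated)
Conditions: (COCl)2, DMF (cat.), CH2Cl2, 0 °C → rt; then Et2NH, Et3N, CH2Cl2, 0 °C
Reagents that add atoms: diethylamine, CCNCC
Why: Acid chloride formation followed by amidation should give the tertiary amide that serves as the directing group for ortho-metalation.

Step 2
Reactants: 4 (R)-epichlorohydrin
Product: 5 (2R)-1-chloropent-4-en-2-ol
Conditions: CH2=CHMgBr, CuI (10 mol %), THF, −78 → −30 °C; 1 M HCl
Reagents that add atoms: vinylmagnesium bromide, C=C[Mg]Br
Why: Copper-catalysed Grignard opening of the epoxide at its unsubstituted carbon (SN2) should outrun chloride displacement, and the stereocentre keeps all four bonds and stays (R).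

Step 3
Reactants: 5 (2R)-1-chloropent-4-en-2-ol
Product: 6 (2R)-2-(prop-2-en-1-yl)oxirane
Conditions: NaOH (powder), Et2O, 0 °C → rt; distil
Reagents that add atoms: none
Why: Intramolecular Williamson etherification of the chlorohydrin alkoxide should close the epoxide without touching the carbinol C–O bond, so the configuration is retained.

Step 4
Reactants: 3 N,N-diethyl-2,5-dimethoxybenzamide, 6 (2R)-2-(prop-2-en-1-yl)oxirane
Product: 8 (3R)-3-allyl-5,8-dimethoxyisochroman-1-one, via hydroxy amide 7 (not isolated)
Conditions: s-BuLi, TMEDA, THF, −78 °C; MgBr2·OEt2, −78 → −40 °C; CuI (10 mol %), 6, −40 → 0 °C; 1 M HCl; then crude 7, TsOH·H2O (1.2 equiv), PhMe, 110 °C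
Reagents that add atoms: none
Why: Directed ortho-metalation should occur at the one ring CH flanked by the amide and a methoxy group, the arylmagnesium/copper species should open the terminal epoxide at CH2 with the stereocentre untouched, and acid-promoted N→O acyl transfer of the hydroxy amide should close the six-membered lactone (ring B) with retention at C3.

Step 5
Reactants: 9 4-(benzyloxy)-4-oxobutanoic acid
Product: 10 benzyl 4-bromo-4-oxobutanoate
Conditions: (COBr)2, DMF (cat.), CH2Cl2, 0 °C → rt; concentrate cold, use at once
Reagents that add atoms: oxalyl bromide, O=C(Br)C(=O)Br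
Why: Vilsmeier-type activation with oxalyl bromide should convert the acid into the acyl bromide under cold, neutral conditions that keep the benzyl ester.

Step 6
Reactants: 8 (3R)-3-allyl-5,8-dimethoxyisochroman-1-one, 10 benzyl 4-bromo-4-oxobutanoate, 11 acetaldehyde
Product: 13 benzyl (2R)-5-[(3R)-5,8-dimethoxy-1-oxoisochroman-3-yl]pentan-2-yl butanedioate, via racemic 1-bromoethyl ester 12 (not isolated)
Conditions: 10 + 11 (2 equiv each), CH2Cl2, −20 °C → rt; then 8 (1 equiv), NiBr2·glyme (NiBr2·MeOCH2CH2OMe, 10 mol %), chiral bis(oxazoline) L* (12 mol %), (EtO)3SiH (3 equiv), K3PO4·H2O (3 equiv), Et2O/DMA, rt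
Reagents that add atoms: none
Why: The acyl bromide should add across the C=O of acetaldehyde to give racemic 1-bromoethyl ester 12, while a chiral divalent nickel hydride (from NiBr2, the silane and the phosphate) inserts the terminal alkene of 8 anti-Markovnikov to a primary alkylnickel; bromine abstraction from 12 then gives a planar α-acyloxyethyl radical that is captured at nickel, and reductive elimination from trivalent nickel forms the CH–CH2 bond. The closest known reaction type is the nickel-hydride-catalysed enantioconvergent alkyl–alkyl coupling of racemic 1-haloalkyl esters with olefins and a hydrosilane, including its four-component form starting from an aldehyde and an acyl bromide. No ring is closed in this step. The new (R) carbinol centre is set by the chiral bis(oxazoline) ligand: both enantiomers of 12 pass through the same radical and the ester carbonyl oxygen binds nickel in the bond-forming event, whereas the C3 centre, four carbons away, should not interfere, so the outcome is catalyst-controlled. The step needs linear regioselectivity, which the monosubstituted alkene secures, and chemoselectivity for the C–Br bond over the lactone, the benzyl ester and the aryl ethers, none of which should react with the nickel hydride or the silane at room temperature.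

Step 7
Reactants: 13 benzyl (2R)-5-[(3R)-5,8-dimethoxy-1-oxoisochroman-3-yl]pentan-2-yl butanedioate
Product: 14 benzyl (2R)-5-[(3R)-1,5,8-trioxo-3,4,5,8-tetrahydro-1H-isochromen-3-yl]pentan-2-yl butanedioate
Conditions: (NH4)2Ce(NO3)6 (2.5 equiv), MeCN/H2O (2:1), 0 °C, 15 min; crude used at once
Reagents that add atoms: water, O
Why: Oxidative demethylation of the 1,4-dimethoxyarene by the one-electron oxidant (ipso attack of water on the arene radical cation, loss of methanol) should give the quinone without involving the esters or the stereocentres.

Step 8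
Reactants: 14 benzyl (2R)-5-[(3R)-1,5,8-trioxo-3,4,5,8-tetrahydro-1H-isochromen-3-yl]pentan-2-yl butanedioate
Product: 15 4-{[(2R)-5-[(3R)-5,8-dihydroxy-1-oxoisochroman-3-yl]pentan-2-yl]oxy}-4-oxobutanoic acid
Conditions: H2 (1 atm), Pd/C (10 % palladium on carbon), EtOAc, rt; filter under argon
Reagents that add atoms: none
Why: Palladium-catalysed hydrogenation should reduce the quinone to the hydroquinone and hydrogenolyse the benzyl ester in the same operation, leaving the lactone, the secondary ester and both stereocentres untouched.

**Compound list**

1 | 2,5-dimethoxybenzoic acid | COc1ccc(OC)c(C(=O)O)c1 | starting material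
2 | 2,5-dimethoxybenzoyl chloride | COc1ccc(OC)c(C(=O)Cl)c1 | intermediate (not isolated)
3 | N,N-diethyl-2,5-dimethoxybenzamide | CCN(CC)C(=O)c1cc(OC)ccc1OC | intermediate
4 | (R)-epichlorohydrin, (2R)-2-(chloromethyl)oxirane | ClC[C@H]1CO1 | starting material
5 | (2R)-1-chloropent-4-en-2-ol | C=CC[C@@H](O)CCl | intermediate
6 | (2R)-2-(prop-2-en-1-yl)oxirane | C=CC[C@@H]1CO1 | intermediate
7 | N,N-diethyl-2-[(2R)-2-hydroxypent-4-en-1-yl]-3,6-dimethoxybenzamide | C=CC[C@@H](O)Cc1c(OC)ccc(OC)c1C(=O)N(CC)CC | intermediate (not isolated)
8 | (3R)-3-allyl-5,8-dimethoxyisochroman-1-one | C=CC[C@@H]1Cc2c(OC)ccc(OC)c2C(=O)O1 | intermediate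
9 | 4-(benzyloxy)-4-oxobutanoic acid | O=C(O)CCC(=O)OCc1ccccc1 | starting material
10 | benzyl 4-bromo-4-oxobutanoate | O=C(Br)CCC(=O)OCc1ccccc1 | intermediate
11 | acetaldehyde | CC=O | starting material
12 | benzyl 1-bromoethyl butanedioate (racemic) | CC(Br)OC(=O)CCC(=O)OCc1ccccc1 | intermediate (not isolated)
13 | benzyl (2R)-5-[(3R)-5,8-dimethoxy-1-oxoisochroman-3-yl]pentan-2-yl butanedioate | C[C@H](CCC[C@@H]1Cc2c(OC)ccc(OC)c2C(=O)O1)OC(=O)CCC(=O)OCc1ccccc1 | intermediate
14 | benzyl (2R)-5-[(3R)-1,5,8-trioxo-3,4,5,8-tetrahydro-1H-isochromen-3-yl]pentan-2-yl butanedioate | C[C@H](CCC[C@@H]1CC2=C(C(=O)O1)C(=O)C=CC2=O)OC(=O)CCC(=O)OCc1ccccc1 | intermediate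
15 | 4-{[(2R)-5-[(3R)-5,8-dihydroxy-1-oxoisochroman-3-yl]pentan-2-yl]oxy}-4-oxobutanoic acid | C[C@H](CCC[C@@H]1Cc2c(O)ccc(O)c2C(=O)O1)OC(=O)CCC(=O)O | target

**Step count**

Total: 8 steps. Longest linear sequence: 6 steps (4 → 5 → 6 → 8 → 13 → 14 → 15; steps 2, 3, 4, 6, 7, 8).

**Steps most likely to fail**

Step 6. The capture of the small α-acyloxyethyl radical may show weak facial discrimination (methyl against the ester oxygen), giving poor control at the new carbinol centre, or reduction of the bromo ester may outrun the coupling. The fallback takes the stereocentre from the chiral pool and makes the neighbouring C=C bond instead; it sets out from 8 and 10. Commercial (R)-but-3-en-2-ol (C[C@H](C=C)O) is acylated with 10 (pyridine, CH2Cl2, 0 °C) to give benzyl (2R)-but-3-en-2-yl butanedioate F1. Olefin cross-metathesis of 8 with an excess of F1 (second-generation Hoveyda–Grubbs catalyst, CH2Cl2, 40 °C) should give benzyl (2R,3E)-5-[(3R)-5,8-dimethoxy-1-oxoisochroman-3-yl]pent-3-en-2-yl butanedioate F2. Homogeneous hydrogenation of the disubstituted alkene (H2, RhCl(PPh3)3, benzene/EtOH) should leave the benzyl ester in place and comes back to the route at 13.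

Step 4. The arylmetal is flanked by two ortho substituents, so the SN2 opening of the epoxide may be slow; base-induced isomerisation of the allyl epoxide to a dienol or metalation at another ring position may compete. The fallback replaces the organometallic route by C–H activation; it sets out from 1 and 6. Carboxylate-directed ortho C–H alkylation of 1 with the terminal epoxide 6 under divalent palladium catalysis (Pd(OAc)2, a mono-N-protected amino acid ligand, KOAc, (CF3)2CHOH, 75 °C), with lactonisation in the same flask, should give 8 directly with the epoxide stereocentre untouched. It comes back to the route at 8 and makes no compound outside the list (F0).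

Step 7. The electron-poor ring may be demethylated incompletely, or the acyl quinone may decompose or be over-oxidised before it is reduced. The fallback avoids the oxidative unmasking by changing the phenol protection before the coupling; it sets out from 8. Demethylation (BBr3, CH2Cl2, −78 → 0 °C) should give (3R)-3-allyl-5,8-dihydroxyisochroman-1-one F3. Benzylation (BnBr, K2CO3, DMF) should give (3R)-3-allyl-5,8-bis(benzyloxy)isochroman-1-one F4. The coupling of step 6 with 10 and 11 under the same nickel conditions should give benzyl (2R)-5-[(3R)-5,8-bis(benzyloxy)-1-oxoisochroman-3-yl]pentan-2-yl butanedioate F5. One hydrogenolysis (H2, Pd/C, EtOAc) removes all three benzyl groups and comes back to the route at 15.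

**Further compounds**

F1 | step 6 | benzyl (2R)-but-3-en-2-yl butanedioate | C[C@H](C=C)OC(=O)CCC(=O)OCc1ccccc1
F2 | step 6 | benzyl (2R,3E)-5-[(3R)-5,8-dimethoxy-1-oxoisochroman-3-yl]pent-3-en-2-yl butanedioate | C[C@H](/C=C/C[C@@H]1Cc2c(OC)ccc(OC)c2C(=O)O1)OC(=O)CCC(=O)OCc1ccccc1
F0 | step 4 | none | none
F3 | step 7 | (3R)-3-allyl-5,8-dihydroxyisochroman-1-one | C=CC[C@@H]1Cc2c(O)ccc(O)c2C(=O)O1
F4 | step 7 | (3R)-3-allyl-5,8-bis(benzyloxy)isochroman-1-one | C=CC[C@@H]1Cc2c(OCc3ccccc3)ccc(OCc3ccccc3)c2C(=O)O1
F5 | step 7 | benzyl (2R)-5-[(3R)-5,8-bis(benzyloxy)-1-oxoisochroman-3-yl]pentan-2-yl butanedioate | C[C@H](CCC[C@@H]1Cc2c(OCc3ccccc3)ccc(OCc3ccccc3)c2C(=O)O1)OC(=O)CCC(=O)OCc1ccccc1
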